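At 3.0 h I read the flask, and the winter run is that same flask followed up to 120 min, so the readings already carry most of the answer.

in all of them: starting material 0.028 M; free catalyst 0.70 mM
- winter: second substrate 0.028 M; solid reagent 0.084 M; temperature 25 °C; the very flask that is asked about, followed so far
- spring: second substrate 0.028 M; solid reagent 0.084 M; temperature 31 °C; run made earlier
- flask: second substrate 0.0280 M; solid reagent 0.0840 M; temperature 25 °C; time 3.0 h

| run | time / min | target / % |
|---|---|---|
| winter | 8.00 | 2 |
| winter | 15.0 | 12 |
| winter | 30.0 | 21 |
| winter | 60.0 | 27 |
| winter | 120 | 32 |
| spring | 8.00 | 5 |
| spring | 15.0 | 10 |
| spring | 30.0 | 22 |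
| spring | 60.0 | 27 |
| spring | 120 | 29 |

(each reading ± 2 percentage points)

- target, in percent of the starting material first charged, at 3.0 h
- what to do for the largest gain in target; "none" if nothing gains more than 2 percentage points (south-east / south-west / north-east / south / none)
- target present, with what was taken out counted in, in percent of the starting material first charged, after north-east
- target present, with what was taken out counted in, in percent of the starting material first charged, after south

- south-east: at 3.0 h add free catalyst, 100% of the amount charged, then wait 50 min
- south-west: at 3.0 h raise the temperature by 10 K, then wait 50 min
- north-east: at 3.0 h take out 90% of the target then present, then wait 50 min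
- south: change nothing and wait 50 min more

- solid reagent is a solid; its amount is given per volume of the solution
- target taken out counts as made
- at the start none of the solid reagent is in solution
- additions bring no volume worth counting

The time scales run in rungs. The first rung is the lag: none of the solid reagent is in solution at the start, and the winter run reads 2% at 8.00 min, then 12% at 15.0 min. Next comes the rise, 9 percentage points between 15.0 min and 30.0 min. Then comes the stall, a slower pace, with 5 points between 60.0 min and 120 min. The spring run, at 31 °C, ends at 29%, which is 3 points from the last winter reading, with a scatter of 2 points on each reading. On the last rung stand the 50 min of waiting, and I expect them to stay inside the margin of 2 points. So I put the flask at about 32% at 3.0 h.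

Yet the winter run stops with 68.0% of the starting material not read as target and the solid reagent charged at 3.00 equivalents. I read this as a worn-out catalyst, which is a judgement, not a proof. My measure is the capacity, the target made per catalyst charged, or turnover number: 12.8. The zero of my scale is that each catalyst in this recipe does that many turnovers, old dose or new. A fresh dose of 100% is then worth about 32 points by this estimate, well above the margin, so I choose south-east.

The forecast gives 33.5%, higher than my figure, 36% after north-east, 35% after south, and south-east, reasoning that “Fresh catalyst helps under both of these”.

The flask gives 31.9%, 31.9% after north-east and 31.9% after south. The choice is south-east, which gains 15 points against 0 points for waiting.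

    starting material + partner + free catalyst → free catalyst + target (k = 3600 M⁻² min⁻¹, Ea = 36.0 kJ mol⁻¹)
    solid reagent ⇌ partner, rate k2*(cs2 - [partner]) while solid is left; crystals form when [partner] > cs2 (solubility = 13.0 mM, k = 0.0460 min⁻¹)
    free catalyst + target → spent catalyst (k = 8.00 M⁻¹ min⁻¹, Ea = 48.0 kJ mol⁻¹)
    second substrate + partner + free catalyst → free catalyst + second product (k = 430 M⁻² min⁻¹, Ea = 48.0 kJ mol⁻¹)
    (constants at 25 °C)

With free catalyst at 83.0% and partner at 0.00460 M at 18.0 min, starting material was turning into target, and that step had 71% of its turnover behind it by 36.0 min. By 90.0 min free catalyst was down to 1.20% with spent catalyst at 98.8%, and target stood at 31.9% up to 1800 min. The added dose made a net 5.86 target per catalyst, below the capacity of 12.8. For the neighbour flask with 0.0018 M of free catalyst, the capacity gives an estimate of 82.3%. The computed result is 38.4%, less than that estimate, at 5.98 per catalyst.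

Readings and results were computed with made-up constants.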